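**Retrosynthetic overview**
1. Feature: the acyl part is an unbranched, fully saturated C22 chain with no functional group from C2 to C22, so its C5–C6 CH2–CH2 bond can be traced back to two primary alkyl radicals. The only ring, the benzene ring of the 2-phenylethyl ester, is bought, and no ring is formed at any stage.
2. C1–C5 fragment: 6-(tert-butoxy)-6-oxohexanoic acid (1) and 2-phenylethanol (2) give the mixed diester 3; removal of the tert-butyl group gives the half-ester 4, which already carries the final ester.
3. C6–C22 fragment: stearic acid (5), used as bought.
4. Key disconnection C5–C6: anodic decarboxylation of 5 and 4 gives the heptadecyl radical 6 and the 5-oxo-5-(2-phenylethoxy)pentyl radical 7, whose cross-combination gives 2-phenylethyl docosanoate (8).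
5. Order of events: esterification, deprotection, then the C–C coupling as the last step; there is no stereocentre to set.

Key step: step 3

Assumption: the target has no stereocentre and no stereogenic double bond, so it is one achiral compound and no stereocontrol is planned; 6-(tert-butoxy)-6-oxohexanoic acid (1) is taken as a purchasable building block.

**Step 1**
Reactants: 1 6-(tert-butoxy)-6-oxohexanoic acid (adipic acid mono-tert-butyl ester); 2 2-phenylethanol
Product: 3 tert-butyl 2-phenylethyl hexanedioate
Conditions: DCC (1.1 equiv), DMAP (0.1 equiv), CH2Cl2, 0 °C → rt; filter, SiO2
Reagents that add atoms: none
Why: Steglich esterification: DCC activates the free carboxylic acid of 1 and DMAP passes the acyl group to the unhindered primary alcohol 2 under neutral conditions that should leave the tert-butyl ester untouched.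

**Step 2**
Reactants: 3 tert-butyl 2-phenylethyl hexanedioate
Product: 4 6-oxo-6-(2-phenylethoxy)hexanoic acid (adipic acid mono(2-phenylethyl) ester)
Conditions: TFA/CH2Cl2 (1:3), rt; evaporate, toluene azeotrope
Reagents that add atoms: none
Why: Acidolysis of a tert-butyl ester by alkyl–oxygen cleavage with loss of isobutene, a pathway open only to the tertiary ester, so the primary 2-phenylethyl ester should survive unchanged.

**Step 3**
Reactants: 4 6-oxo-6-(2-phenylethoxy)hexanoic acid; 5 stearic acid (octadecanoic acid)
Product: 8 2-phenylethyl docosanoate, via heptadecyl radical 6 (not isolated), via 5-oxo-5-(2-phenylethoxy)pentyl radical 7 (not isolated)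
Conditions: 5 (4 equiv), KOH (0.05 equiv per mol of acid), MeOH, 50 °C, undivided cell, smooth Pt anode/Pt cathode, constant current ca. 0.25 A cm⁻², periodic polarity reversal; stopped while still weakly acidic, then AcOH; SiO2 (hexane → hexane/EtOAc)
Reagents that add atoms: none
Why: Mixed (crossed) Kolbe electrolysis: the potassium carboxylates of 5 and 4 are oxidised at the carboxylate-covered platinum anode, each loses CO2, and the radicals 6 and 7 combine at the electrode surface to form the C5–C6 bond of the docosanoyl chain. The closest known reaction type is the crossed Kolbe chain extension of a fatty acid with a dicarboxylic acid half-ester, which is established for long unbranched chains. No ring is closed and no stereocentre is formed, so neither a mode of ring closure nor stereocontrol arises. Both radicals are unstabilised primary alkyl radicals without α-branching or α-heteroatom, so radical coupling should win over further oxidation to carbocations (Hofer–Moest pathway), helped by the high current density, the weakly acidic medium and the smooth platinum surface. The step needs cross- over homo-coupling, which is only statistical; the excess of cheap 5 should steer most of radical 7 into the cross product, and the two symmetric dimers (a C34 alkane and a C10 diester) differ enough in polarity from the monoester 8 to be removed on silica. The spectator groups should survive because the ester sits four carbons from the radical centre, the adsorbed carboxylate layer keeps the unactivated phenyl ring away from the anode, and stopping while free acid remains prevents methoxide from building up and exchanging the 2-phenylethyl ester.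

**Compound list**
1 | 6-(tert-butoxy)-6-oxohexanoic acid (adipic acid mono-tert-butyl ester) | CC(C)(C)OC(=O)CCCCC(=O)O | starting material
2 | 2-phenylethanol | OCCc1ccccc1 | starting material
3 | tert-butyl 2-phenylethyl hexanedioate | CC(C)(C)OC(=O)CCCCC(=O)OCCc1ccccc1 | intermediate
4 | 6-oxo-6-(2-phenylethoxy)hexanoic acid (adipic acid mono(2-phenylethyl) ester) | OC(=O)CCCCC(=O)OCCc1ccccc1 | intermediate
5 | stearic acid (octadecanoic acid) | CCCCCCCCCCCCCCCCCC(=O)O | starting material
6 | heptadecyl radical | [CH2]CCCCCCCCCCCCCCCC | intermediate
7 | 5-oxo-5-(2-phenylethoxy)pentyl radical | [CH2]CCCC(=O)OCCc1ccccc1 | intermediate
8 | 2-phenylethyl docosanoate | CCCCCCCCCCCCCCCCCCCCCC(=O)OCCc1ccccc1 | target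

**Total step count:** 3
**Longest linear sequence:** 3 steps (1 → 3 → 4 → 8)

**Steps most likely to fail**

Step 3 (crossed Kolbe electrolysis). The anode may become passivated by a waxy film of long-chain products or by oxidative attack on the phenyl ring. The 2-phenylethyl ester may be exchanged for a methyl ester by cathodically formed base in methanol. The half-ester radical may be lost to homo-coupling and disproportionation. The fallback takes the arene and the primary ester out of the cell and sets out from 1 and 5. Co-electrolysis of 1 with an excess of 5 under the same crossed Kolbe conditions should give tert-butyl docosanoate F1, whose ester neither exchanges in methanol nor carries an oxidisable ring; it would be separated from the two symmetric dimers on silica. Treatment with TFA in CH2Cl2 should then give docosanoic acid F2, and Fischer esterification of F2 with 2 (cat. TsOH, toluene, Dean–Stark) comes back to the route at 8.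

Step 1 (carbodiimide esterification). The activated acid may rearrange to an unreactive N-acylurea before the alcohol attacks, and urea residues may be carried into the next step. The fallback reverses the mode of activation and sets out from 1 and 2. In a Mitsunobu esterification (PPh3, DIAD, THF, 0 °C → rt) the alcohol 2 is activated as its alkoxyphosphonium ion and the carboxylate of 1 acts as the nucleophile. This should give the mixed diester directly and comes back at 3.

Step 2 (tert-butyl ester acidolysis). Cleavage may stall, or the tert-butyl cation may be trapped by the phenyl ring instead of escaping as gas. The fallback does without a protecting group and sets out from 2. Heating 2 with a threefold excess of adipic acid (OC(=O)CCCCC(=O)O) and cat. TsOH in toluene/1,4-dioxane with azeotropic removal of water should give statistical mono-esterification. The half-ester is extracted into aqueous NaHCO3 away from neutral over-esterified material and freed from the water-soluble diacid on acidification and washing. This comes back to the route at 4.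

**Further compounds**
F1 | step 3 | tert-butyl docosanoate | CCCCCCCCCCCCCCCCCCCCCC(=O)OC(C)(C)C
F2 | step 3 | docosanoic acid | CCCCCCCCCCCCCCCCCCCCCC(=O)O
F0 | step 1 | none | none
F0 | step 2 | none | none
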